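## The problem

Target 20 is a linear tetramer: four six-membered carbocycles joined in a row by three CH2 bridges. Ring A is a non-aromatic 2-butanoyl-3,5-dihydroxy-4,4-dimethylcyclohexa-2,5-dien-1-one. Rings B and C are butanoylphloroglucinols whose two remaining ring carbons, C3 and C5, each carry a different arylmethyl arm. Ring D is a butanoylphloroglucinol with a methyl group on C3 and one arm on C5. There is no stereocentre (C4 of ring A carries two methyl groups), so only the order A–B–C–D and the site of each new bond need control. The central difficulty is that C3 and C5 of a free butanoylphloroglucinol are equivalent and equally nucleophilic, so condensation with formaldehyde or with a quinone methide gives mixtures of mono- and bis-alkylated rings and of oligomers in the wrong order. The molecule is also fragile. Each bridge is flanked by ortho hydroxyls and can be expelled as an ortho-quinone methide in hot alkali, which scrambles the ring order. Strong acid closes the flanking phenols to xanthenes and cleaves the butanoyl groups. Ring A is a vinylogous acid open to retro-Claisen loss of its acyl group, and the polyphenolates oxidise in air. The enabling feature is that rings C and B are isomers of a 3-substituted 4-hydroxy-6-(2-oxopentyl)-2-pyrone. The lactone carbonyl C2 maps onto a C–OH carbon, C3 onto an arm-bearing carbon, C4 onto C–OH, C5 onto the remaining CH, C6 with the ring oxygen onto C–OH, and the side-chain CH2 onto the butanoyl-bearing carbon. In the pyrone only C3 is strongly nucleophilic, so it accepts exactly one arm, and its conversion into the arene then releases exactly one new nucleophilic carbon for the next bridge.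

## Retrosynthesis

**Bridge A–B (20 to 17 and 18).** The bond between the bridging CH2 and C6 of ring A is cut first. Ring A is the only non-aromatic and the most base-sensitive ring, so it should not pass through any alkoxide step. Cutting an inner bridge instead would require an A–B dimer with a free carbon on ring B, which brings back the double-alkylation problem. The precursors are the B–C–D trimer as its Mannich base 17 (giving quinone methide 19 on heating) and butanoylfilicinic acid 18. Each has a single reactive carbon, so the forward step only needs a clean Michael addition of the enolic C6 of 18 to 19.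

**Ring A (18 to 6).** One C4–CH3 bond is cut, which leads back to 1-(2,4,6-trihydroxy-3-methylphenyl)butan-1-one 6, the same ketone that serves as ring D. The forward step is a dearomative C-methylation at the methyl-bearing carbon.

**Aminomethyl arm (17 to 16).** The C–CH2N bond on ring B is cut. Trimer 16 has one free aromatic carbon, so a Mannich reaction can go to only one site.

**Ring B (16 to 14 through 15).** The ring bond between the butanoyl-bearing carbon of ring B and the neighbouring C–OH carbon on the arm side is cut, which unfolds ring B into pyrone 14. The neighbouring cut, the B–C bridge itself, would lead to 12 and free butanoylphloroglucinol with its two equivalent carbons. The pyrone removes that ambiguity. The forward reaction is lactone opening to ester 15 and Claisen reclosure.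

**Bridge B–C (14 to 12 and 3 through 13).** The bond between pyrone C3 and the CH2 is cut. The partners are the C–D dimer Mannich base 12 (giving quinone methide 13) and 4-hydroxy-6-(2-oxopentyl)-2H-pyran-2-one 3. Ring C in 12 has no free carbon left and 3 has one nucleophilic carbon. Mannich base 12 comes from dimer 11 by aminomethylation of its single free carbon.

**Ring C (11 to 9 through 10).** This is the same ring cut as for ring B, between the butanoyl-bearing carbon and the adjacent C–OH carbon of ring C. Precursor 9 is the pyrone carrying ring D on C3. The forward step has to fold the opened chain 10 in the Claisen sense and not the aldol sense.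

**Bridge C–D (9 to 7 and 3 through 8).** The bond between pyrone C3 and the CH2 is cut. Mannich base 7 of ring D gives quinone methide 8, and 7 is made from 6 at its only free carbon.

**Ring D ketone (6 to 4 and 5).** The aryl–acyl bond is cut, giving 2-methylphloroglucinol 4 and butanoyl chloride 5. The two free carbons of 4 are equivalent and the first acyl group deactivates the ring.

**Pyrone side chain (3 to 1 and 2).** The bond between the side-chain CH2 and the ketone carbon is cut, giving 4-hydroxy-6-methyl-2H-pyran-2-one 1 and methyl butanoate 2. The forward step is acylation of the pyrone dianion at its methyl carbon. Pyrone 3 is used twice and ketone 6 twice, so four commercial compounds supply all four rings.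

## Roads not taken

**Alternative 1: benzannulation of a cyclobutenone with a siloxyalkyne to build ring C.**
- Cut: two ring bonds of ring C. One runs from the carbon that becomes a new phenol carbon to the carbon bearing the ring D arm. The other runs from the silyloxy carbon to the carbon bearing the ring B arm.
- Forward: siloxyalkyne A2 (fragment 1, carrying perbenzylated ring D) is heated with 3-ethoxy-2-arylmethylcyclobutenone A3 (fragment 2, carrying tribenzylated ring B). A cascade of four pericyclic steps follows: ring opening to a vinylketene, [2+2] addition, a second ring opening, and six-electron closure. It gives A1, in which ring C appears as a mono-phenol with one ethyl ether and one silyl ether.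
- Merits: the two halves are joined in the ring-forming step, both arms of ring C are placed by construction, the three oxygens emerge differentiated, and no base touches a bridge.
- Weak points: A1 has no butanoyl group on ring C. It would have to be added at the free carbon by a Lewis-acid acylation that six benzyl ethers and a silyl ether are unlikely to survive. The ring C ethyl ether needs a hard dealkylation late in the route. A3 has its substituent on C2, whereas the usual ketene–ethoxyacetylene cycloaddition places it on C4. A2 requires an ester-to-ynolate homologation on a fully substituted arene. Ring B still has to be bridged to ring A afterwards.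
- Comparison: this route is better in regiochemical certainty and in avoiding alkoxide. The chosen plan offsets that with no protecting groups, with the butanoyl group arriving with each ring, and with one two-step cycle used twice on intermediates that each have one reactive carbon.

**Alternative 2: insertion of a ring D aryne into a ring C aldehyde.**
- Cut: the C–D bridge at the bond between CH2 and ring D, together with the adjacent aryl–oxygen bond of ring D. The bridge carbon is the formyl carbon of ring C.
- Forward: CsF releases the aryne from silyl triflate A5. The aryne adds across the C=O of aldehyde A6 to give a benzoxete, which opens to an ortho-quinone methide. Hantzsch ester reduces this in the same flask to the methylene, giving A4. No ring is formed.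
- Merits: the phenols stay benzylated, so bridge exchange in base is excluded. The flanking benzyloxy group should direct the carbonyl oxygen to the aryne carbon next to the methyl group. The final hydrogenolysis over Pd/C is mild.
- Weak points: A5 is a hexasubstituted benzene that needs a long preparation. The butanoyl ketones of A5 and A6 are competing carbonyl partners. The quinone methide from an aryne–aldehyde adduct is normally captured by a second aryne to give a xanthene, and interception by a hydride donor is unproven in so hindered a case. The step makes one bridge only, so rings C and B would each need an equally elaborate aryne or a return to classical couplings.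
- Comparison: this route is better in bridge stability during assembly. The chosen plan is much shorter and builds rings and bridges together from a cheap pyrone.

**Alternative 3: ring B from a bis-silyloxy diene and an alkoxy-ynone.**
- Cut: two bonds of ring B. One joins the arm-bearing carbon to the ethoxy carbon. The other joins the butanoyl-bearing carbon to the former ester carbon.
- Forward: diene A8 (fragment 1, whose terminal carbon carries the perbenzylated C–D arm) adds to 1-ethoxyhex-1-yn-3-one A9 (fragment 2) in the polarity-matched sense. Loss of methanol and the silyl groups gives A7, with ring B as a diphenol monoethyl ether bearing one free carbon.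
- Merits: as in the chosen plan, the butanoyl group arrives with the ring and exactly one free carbon results. The conditions are neutral, which is milder than refluxing alkoxide.
- Weak points: A8 must be made by double silylation of a β-keto ester in the presence of two enolisable aryl butanoyl ketones. Its substituted diene terminus is hindered. The C–D dimer inside it must first be made by another method that already solves the two-arm problem of ring C, so the main difficulty is moved and not removed. An ethyl ether and six benzyl ethers must be cleaved at the end.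
- Comparison: this route is better in mildness of the ring-forming step. The chosen plan solves rings C and B with one reagent and needs no protecting groups.

Key step: step 5

## Route

Assumption: pyrones, phloroglucinols and ring A are drawn in the tautomeric form of the target SMILES; in the flask they react as lithium, magnesium or ammonium salts and are written here in the neutral form obtained after work-up.

Step 1
Reactants: 1 4-hydroxy-6-methyl-2H-pyran-2-one; 2 methyl butanoate
Product: 3 4-hydroxy-6-(2-oxopentyl)-2H-pyran-2-one
Conditions: 1 (2.1 equiv), LiN(i-Pr)2 (4.2 equiv), THF, −78 °C; then 2 (1.0 equiv), −78 to 0 °C; 1 M HCl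
Reagents that add atoms: none
Why: Claisen-type C-acylation of the pyrone dianion at its terminal (6-methyl) carbanion, a known route to 6-(2-oxoalkyl)-4-hydroxy-2-pyrones. The second equivalent of dianion stores the more acidic product as its trianion, so no free amide base remains to enolise the ester and no second acylation occurs.

Step 2
Reactants: 4 2-methylbenzene-1,3,5-triol (2-methylphloroglucinol); 5 butanoyl chloride
Product: 6 1-(2,4,6-trihydroxy-3-methylphenyl)butan-1-one
Conditions: AlCl3 (3.5 equiv), PhNO2/CH2Cl2, 0 to 50 °C; aq. HCl
Reagents that add atoms: none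
Why: Friedel–Crafts acylation of a phloroglucinol. The two free ring carbons of 4 are equivalent, and the first acyl group, held in an aluminium chelate, deactivates the ring against a second acylation.

Step 3
Reactants: 6 1-(2,4,6-trihydroxy-3-methylphenyl)butan-1-one
Product: 7 1-{3-[(dimethylamino)methyl]-2,4,6-trihydroxy-5-methylphenyl}butan-1-one
Conditions: CH2=NMe2+ I− (1.1 equiv), MeCN, 0 °C to rt; aq. NaHCO3
Reagents that add atoms: N,N-dimethylmethyleneiminium iodide, C=[N+](C)C.[I-]
Why: Phenolic Mannich reaction with a preformed iminium salt. Ketone 6 has a single free ring carbon, so one regioisomer is possible, and with no free formaldehyde present the diarylmethane by-product is avoided.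

Step 4
Reactants: 7 1-{3-[(dimethylamino)methyl]-2,4,6-trihydroxy-5-methylphenyl}butan-1-one; 3 4-hydroxy-6-(2-oxopentyl)-2H-pyran-2-one
Product: 9 3-[(3-butanoyl-2,4,6-trihydroxy-5-methylphenyl)methyl]-4-hydroxy-6-(2-oxopentyl)-2H-pyran-2-one, via ring D ortho-quinone methide 8 (not isolated)
Conditions: 3 (1.3 equiv), 1,4-dioxane, 90–100 °C, N2 sweep; dilute HCl wash
Reagents that add atoms: none
Why: Thermal loss of dimethylamine from the ortho-hydroxybenzylamine gives quinone methide 8, which is trapped in a Michael addition by C3 of the pyrone, the known alkylation of 4-hydroxy-2-pyrones and 4-hydroxycoumarins by phenolic Mannich bases. Ring D has no free ring carbon left, so 8 cannot oligomerise through carbon, and the side-chain CH2 of 3 is not ionised under these neutral conditions.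

Step 5
Reactants: 9 3-[(3-butanoyl-2,4,6-trihydroxy-5-methylphenyl)methyl]-4-hydroxy-6-(2-oxopentyl)-2H-pyran-2-one
Product: 11 1-{3-[(3-butanoyl-2,4,6-trihydroxyphenyl)methyl]-2,4,6-trihydroxy-5-methylphenyl}butan-1-one (C–D dimer), via open-chain trioxo ester 10 (not isolated)
Conditions: Mg(OMe)2 (8 equiv), MeOH, reflux, Ar, degassed; cold 1 M HCl
Reagents that add atoms: none
Why: Methoxide from Mg(OMe)2 adds to the lactone carbonyl of 9 and opens the ring to the magnesium chelate of trioxo ester 10, in which pyrone C2 to C6 and the side-chain CH2 have become chain carbons C1 to C6. The carbon between the C5 and C7 ketones (the former side-chain CH2) then attacks the ester carbonyl in a 6-exo-trig addition, and loss of methoxide gives a 2-butanoylcyclohexane-1,3,5-trione that enolises to the arene; ring C is thus closed by the bond between its butanoyl-bearing carbon and the hydroxyl-bearing carbon that was the lactone carbonyl. The closest known reaction is the Mg(OMe)2-induced conversion of 6-(2-oxoalkyl)-4-hydroxy-2-pyrones into acylphloroglucinols by ring opening and Claisen (Dieckmann-type) condensation. The selectivity needed is Claisen against aldol folding: the aldol route requires the ester α-carbon, here tertiary because it carries the ring D arm, to attack the butanoyl ketone, and its adduct holds a quaternary carbon that cannot aromatise without losing the ester carbon, so it should revert, while magnesium chelation of the 3,5,7-trioxo array holds the chain in the Claisen fold. If an ortho phenoxide of ring D captures the ester as a six-membered aryl lactone, the same carbanion attacks that lactone carbonyl and the phenoxide leaves, so this detour also ends in 11. No stereocentre is formed, and the former pyrone C5 emerges as the single free carbon of ring C.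

Step 6
Reactants: 11 1-{3-[(3-butanoyl-2,4,6-trihydroxyphenyl)methyl]-2,4,6-trihydroxy-5-methylphenyl}butan-1-one
Product: 12 1-[3-({3-butanoyl-5-[(dimethylamino)methyl]-2,4,6-trihydroxyphenyl}methyl)-2,4,6-trihydroxy-5-methylphenyl]butan-1-one
Conditions: CH2=NMe2+ I− (1.1 equiv), MeCN/DMF, 0 °C to rt; aq. NaHCO3
Reagents that add atoms: N,N-dimethylmethyleneiminium iodide, C=[N+](C)C.[I-]
Why: Phenolic Mannich reaction. The only unsubstituted aromatic carbon of 11 is C5 of ring C, and the mild, non-basic conditions leave the C–D bridge untouched.

Step 7
Reactants: 12 1-[3-({3-butanoyl-5-[(dimethylamino)methyl]-2,4,6-trihydroxyphenyl}methyl)-2,4,6-trihydroxy-5-methylphenyl]butan-1-one; 3 4-hydroxy-6-(2-oxopentyl)-2H-pyran-2-one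
Product: 14 3-{[3-butanoyl-5-[(3-butanoyl-2,4,6-trihydroxy-5-methylphenyl)methyl]-2,4,6-trihydroxyphenyl]methyl}-4-hydroxy-6-(2-oxopentyl)-2H-pyran-2-one, via ring C ortho-quinone methide 13 (not isolated)
Conditions: 3 (1.5 equiv), 1,4-dioxane, 90–100 °C, N2 sweep; dilute HCl wash
Reagents that add atoms: none
Why: Same quinone methide Michael addition as in step 4. Rings C and D are fully substituted, so 13 can be captured only by C3 of the pyrone.

Step 8
Reactants: 14 3-{[3-butanoyl-5-[(3-butanoyl-2,4,6-trihydroxy-5-methylphenyl)methyl]-2,4,6-trihydroxyphenyl]methyl}-4-hydroxy-6-(2-oxopentyl)-2H-pyran-2-one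
Product: 16 1-{3-[(3-butanoyl-2,4,6-trihydroxyphenyl)methyl]-5-[(3-butanoyl-2,4,6-trihydroxy-5-methylphenyl)methyl]-2,4,6-trihydroxyphenyl}butan-1-one (B–C–D trimer), via open-chain trioxo ester 15 (not isolated)
Conditions: Mg(OMe)2 (12 equiv), MeOH, reflux, Ar, degassed; cold 1 M HCl
Reagents that add atoms: none
Why: Second use of the pyrone-to-acylphloroglucinol ring transformation (lactone opening, 6-exo-trig Claisen closure, enolisation), now closing ring B. The arm on the ester α-carbon again disfavours the aldol fold, and ring B emerges with one free carbon.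

Step 9
Reactants: 16 1-{3-[(3-butanoyl-2,4,6-trihydroxyphenyl)methyl]-5-[(3-butanoyl-2,4,6-trihydroxy-5-methylphenyl)methyl]-2,4,6-trihydroxyphenyl}butan-1-one
Product: 17 1-{3-({3-butanoyl-5-[(dimethylamino)methyl]-2,4,6-trihydroxyphenyl}methyl)-5-[(3-butanoyl-2,4,6-trihydroxy-5-methylphenyl)methyl]-2,4,6-trihydroxyphenyl}butan-1-one
Conditions: CH2=NMe2+ I− (1.1 equiv), MeCN/DMF, 0 °C to rt; aq. NaHCO3
Reagents that add atoms: N,N-dimethylmethyleneiminium iodide, C=[N+](C)C.[I-]
Why: Phenolic Mannich reaction at the single free aromatic carbon of 16 (C5 of ring B).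

Step 10
Reactants: 6 1-(2,4,6-trihydroxy-3-methylphenyl)butan-1-one
Product: 18 2-butanoyl-3,5-dihydroxy-4,4-dimethylcyclohexa-2,5-dien-1-one (butanoylfilicinic acid)
Conditions: NaOMe (3.0 equiv), MeI (1.1 equiv), MeOH, 0 °C to rt; 1 M HCl
Reagents that add atoms: iodomethane, CI
Why: Dearomative C-methylation of an acylphloroglucinol polyanion, the second stage of the known conversion of acylphloroglucinols into acylfilicinic acids. Attack through the methyl-bearing carbon gives the 4,4-dimethyl dienone, a vinylogous acid whose anion is a poorer nucleophile than the aromatic isomer, and a near-stoichiometric charge of iodomethane limits further methylation.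

Step 11
Reactants: 17 1-{3-({3-butanoyl-5-[(dimethylamino)methyl]-2,4,6-trihydroxyphenyl}methyl)-5-[(3-butanoyl-2,4,6-trihydroxy-5-methylphenyl)methyl]-2,4,6-trihydroxyphenyl}butan-1-one; 18 2-butanoyl-3,5-dihydroxy-4,4-dimethylcyclohexa-2,5-dien-1-one
Product: 20 2-butanoyl-6-{[3-butanoyl-5-({3-butanoyl-5-[(3-butanoyl-2,4,6-trihydroxy-5-methylphenyl)methyl]-2,4,6-trihydroxyphenyl}methyl)-2,4,6-trihydroxyphenyl]methyl}-3,5-dihydroxy-4,4-dimethylcyclohexa-2,5-dien-1-one (CNP0246352.0), via ring B ortho-quinone methide 19 (not isolated)
Conditions: 18 (1.5 equiv), 1,4-dioxane, 80–90 °C, N2 sweep; dilute HCl wash; crystallisation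
Reagents that add atoms: none
Why: Loss of dimethylamine from 17, assisted by the acidic partner 18, gives quinone methide 19, and Michael addition of the enolic C6 of 18 forms the last bridge. This is the stepwise form of the classical methylene coupling of an acylfilicinic acid with an acylphloroglucinol, and since each partner has one reactive carbon only the A–B bridge can form.

## Compound list

1 | 4-hydroxy-6-methyl-2H-pyran-2-one | CC1=CC(O)=CC(=O)O1 | starting material
2 | methyl butanoate | CCCC(=O)OC | starting material
3 | 4-hydroxy-6-(2-oxopentyl)-2H-pyran-2-one | CCCC(=O)CC1=CC(O)=CC(=O)O1 | intermediate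
4 | 2-methylbenzene-1,3,5-triol | Cc1c(O)cc(O)cc1O | starting material
5 | butanoyl chloride | CCCC(=O)Cl | starting material
6 | 1-(2,4,6-trihydroxy-3-methylphenyl)butan-1-one | CCCC(=O)c1c(O)cc(O)c(C)c1O | intermediate
7 | 1-{3-[(dimethylamino)methyl]-2,4,6-trihydroxy-5-methylphenyl}butan-1-one | CCCC(=O)c1c(O)c(CN(C)C)c(O)c(C)c1O | intermediate
8 | 2-butanoyl-3,5-dihydroxy-4-methyl-6-methylidenecyclohexa-2,4-dien-1-one (ring D ortho-quinone methide) | C=C1C(=O)C(C(=O)CCC)=C(O)C(C)=C1O | intermediate (not isolated)
9 | 3-[(3-butanoyl-2,4,6-trihydroxy-5-methylphenyl)methyl]-4-hydroxy-6-(2-oxopentyl)-2H-pyran-2-one | CCCC(=O)CC1=CC(O)=C(Cc2c(O)c(C)c(O)c(C(=O)CCC)c2O)C(=O)O1 | intermediate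
10 | methyl 2-[(3-butanoyl-2,4,6-trihydroxy-5-methylphenyl)methyl]-3,5,7-trioxodecanoate | CCCC(=O)CC(=O)CC(=O)C(Cc1c(O)c(C)c(O)c(C(=O)CCC)c1O)C(=O)OC | intermediate (not isolated)
11 | 1-{3-[(3-butanoyl-2,4,6-trihydroxyphenyl)methyl]-2,4,6-trihydroxy-5-methylphenyl}butan-1-one (C–D dimer) | CCCC(=O)c1c(O)cc(O)c(Cc2c(O)c(C)c(O)c(C(=O)CCC)c2O)c1O | intermediate
12 | 1-[3-({3-butanoyl-5-[(dimethylamino)methyl]-2,4,6-trihydroxyphenyl}methyl)-2,4,6-trihydroxy-5-methylphenyl]butan-1-one | CCCC(=O)c1c(O)c(CN(C)C)c(O)c(Cc2c(O)c(C)c(O)c(C(=O)CCC)c2O)c1O | intermediate
13 | 2-butanoyl-4-[(3-butanoyl-2,4,6-trihydroxy-5-methylphenyl)methyl]-3,5-dihydroxy-6-methylidenecyclohexa-2,4-dien-1-one (ring C ortho-quinone methide) | C=C1C(=O)C(C(=O)CCC)=C(O)C(Cc2c(O)c(C)c(O)c(C(=O)CCC)c2O)=C1O | intermediate (not isolated)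
14 | 3-{[3-butanoyl-5-[(3-butanoyl-2,4,6-trihydroxy-5-methylphenyl)methyl]-2,4,6-trihydroxyphenyl]methyl}-4-hydroxy-6-(2-oxopentyl)-2H-pyran-2-one | CCCC(=O)CC1=CC(O)=C(Cc2c(O)c(Cc3c(O)c(C)c(O)c(C(=O)CCC)c3O)c(O)c(C(=O)CCC)c2O)C(=O)O1 | intermediate
15 | methyl 2-{[3-butanoyl-5-[(3-butanoyl-2,4,6-trihydroxy-5-methylphenyl)methyl]-2,4,6-trihydroxyphenyl]methyl}-3,5,7-trioxodecanoate | CCCC(=O)CC(=O)CC(=O)C(Cc1c(O)c(Cc2c(O)c(C)c(O)c(C(=O)CCC)c2O)c(O)c(C(=O)CCC)c1O)C(=O)OC | intermediate (not isolated)
16 | 1-{3-[(3-butanoyl-2,4,6-trihydroxyphenyl)methyl]-5-[(3-butanoyl-2,4,6-trihydroxy-5-methylphenyl)methyl]-2,4,6-trihydroxyphenyl}butan-1-one (B–C–D trimer) | CCCC(=O)c1c(O)cc(O)c(Cc2c(O)c(Cc3c(O)c(C)c(O)c(C(=O)CCC)c3O)c(O)c(C(=O)CCC)c2O)c1O | intermediate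
17 | 1-{3-({3-butanoyl-5-[(dimethylamino)methyl]-2,4,6-trihydroxyphenyl}methyl)-5-[(3-butanoyl-2,4,6-trihydroxy-5-methylphenyl)methyl]-2,4,6-trihydroxyphenyl}butan-1-one | CCCC(=O)c1c(O)c(CN(C)C)c(O)c(Cc2c(O)c(Cc3c(O)c(C)c(O)c(C(=O)CCC)c3O)c(O)c(C(=O)CCC)c2O)c1O | intermediate
18 | 2-butanoyl-3,5-dihydroxy-4,4-dimethylcyclohexa-2,5-dien-1-one | CCCC(=O)C1=C(O)C(C)(C)C(O)=CC1=O | intermediate
19 | 2-butanoyl-4-{[3-butanoyl-5-[(3-butanoyl-2,4,6-trihydroxy-5-methylphenyl)methyl]-2,4,6-trihydroxyphenyl]methyl}-3,5-dihydroxy-6-methylidenecyclohexa-2,4-dien-1-one (ring B ortho-quinone methide) | C=C1C(=O)C(C(=O)CCC)=C(O)C(Cc2c(O)c(Cc3c(O)c(C)c(O)c(C(=O)CCC)c3O)c(O)c(C(=O)CCC)c2O)=C1O | intermediate (not isolated)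
20 | 2-butanoyl-6-{[3-butanoyl-5-({3-butanoyl-5-[(3-butanoyl-2,4,6-trihydroxy-5-methylphenyl)methyl]-2,4,6-trihydroxyphenyl}methyl)-2,4,6-trihydroxyphenyl]methyl}-3,5-dihydroxy-4,4-dimethylcyclohexa-2,5-dien-1-one | CCCC(=O)C1=C(O)C(C)(C)C(O)=C(Cc2c(O)c(Cc3c(O)c(Cc4c(O)c(C)c(O)c(C(=O)CCC)c4O)c(O)c(C(=O)CCC)c3O)c(O)c(C(=O)CCC)c2O)C1=O | target

## Step count and least certain steps

Total: 11 steps. Longest linear sequence: 9 steps (steps 2, 3, 4, 5, 6, 7, 8, 9 and 11).

**Step 5 (key step) and its repetition, step 8.**
- Risk: retro-Michael expulsion of an existing arm as a quinone methide in refluxing alkoxide, followed by recombination, would exchange the bridges and scramble the ring order. The danger grows in step 8, where a finished C–D bridge is exposed as well.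
- Risk: the aldol fold could be followed by loss of the ester carbon, draining material to a resorcinol.
- Risk: the pyronate, a vinylogous carboxylate, may be opened only slowly by methoxide.
- Fallback: leave the pyrone aside for the ring concerned and set out from Mannich base 7. Heat it in dioxane with a three- to five-fold excess of 1-(2,4,6-trihydroxyphenyl)butan-1-one F1, made from commercial benzene-1,3,5-triol and 5 with AlCl3. The two free carbons of F1 are equivalent, and the excess, which is recoverable, suppresses double alkylation through quinone methide 8. The fallback returns to the route at 11. The same reagent F1 heated with 12 would replace steps 7 and 8 and return at 16.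

**Step 4 (and its repetition, step 7).**
- Risk: slow release of the quinone methide from the zwitterionic Mannich base.
- Risk: condensation of the liberated dimethylamine with the oxopentyl ketone or with the lactone of 3.
- Risk: reversible O-alkylation that holds back material.
- Fallback: reverse the polarity, setting out from 3 and 6. Aminomethylate 3 at C3 with N,N-dimethylmethyleneiminium iodide to give 3-[(dimethylamino)methyl]-4-hydroxy-6-(2-oxopentyl)-2H-pyran-2-one F2. This betaine loses dimethylamine near room temperature to give 3-methylidene-6-(2-oxopentyl)-2H-pyran-2,4(3H)-dione F3, which is trapped by the single free ring carbon of 6. The fallback returns at 9.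

**Step 10.**
- Risk: poor site selectivity between the methyl-bearing and the free ring carbon.
- Risk: over-methylation and O-methylation.
- Fallback: use a substrate with only one alkylatable carbon, setting out from 5 and commercial benzene-1,3,5-triol. Double Friedel–Crafts acylation with AlCl3 gives 1,1'-(2,4,6-trihydroxy-1,3-phenylene)di(butan-1-one) F4. Exhaustive methylation with NaOMe and iodomethane at its only free carbon gives 2,6-dibutanoyl-3,5-dihydroxy-4,4-dimethylcyclohexa-2,5-dien-1-one F5. Controlled protodeacylation of one butanoyl group in warm aqueous H2SO4, stopped at partial conversion, returns at 18.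

**Step 11.**
- Risk: sluggish methide formation from the hindered trimer.
- Risk: bridge exchange at the temperature needed to expel dimethylamine.
- Risk: retro-Claisen loss of the butanoyl group of ring A under the liberated amine.
- Fallback: reverse the polarity, setting out from 16 and 18 and omitting step 9. Aminomethylate 18 with N,N-dimethylmethyleneiminium iodide to give 2-butanoyl-6-[(dimethylamino)methyl]-3,5-dihydroxy-4,4-dimethylcyclohexa-2,5-dien-1-one F6. This ionises at or slightly above room temperature to 2-butanoyl-3-hydroxy-4,4-dimethyl-6-methylidenecyclohex-2-ene-1,5-dione F7, which is captured by the single free carbon of ring B in 16. The fallback returns at 20.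

## Further compounds

F1 | step 5 | 1-(2,4,6-trihydroxyphenyl)butan-1-one | CCCC(=O)c1c(O)cc(O)cc1O
F2 | step 4 | 3-[(dimethylamino)methyl]-4-hydroxy-6-(2-oxopentyl)-2H-pyran-2-one | CCCC(=O)CC1=CC(O)=C(CN(C)C)C(=O)O1
F3 | step 4 | 3-methylidene-6-(2-oxopentyl)-2H-pyran-2,4(3H)-dione | CCCC(=O)CC1=CC(=O)C(=C)C(=O)O1
F4 | step 10 | 1,1'-(2,4,6-trihydroxy-1,3-phenylene)di(butan-1-one) | CCCC(=O)c1c(O)cc(O)c(C(=O)CCC)c1O
F5 | step 10 | 2,6-dibutanoyl-3,5-dihydroxy-4,4-dimethylcyclohexa-2,5-dien-1-one | CCCC(=O)C1=C(O)C(C)(C)C(O)=C(C(=O)CCC)C1=O
F6 | step 11 | 2-butanoyl-6-[(dimethylamino)methyl]-3,5-dihydroxy-4,4-dimethylcyclohexa-2,5-dien-1-one | CCCC(=O)C1=C(O)C(C)(C)C(O)=C(CN(C)C)C1=O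
F7 | step 11 | 2-butanoyl-3-hydroxy-4,4-dimethyl-6-methylidenecyclohex-2-ene-1,5-dione | CCCC(=O)C1=C(O)C(C)(C)C(=O)C(=C)C1=O
A1 | alternative 1 | protected B–C–D trimer with ring C as a mono-phenol bearing one ethyl ether and one triisopropylsilyl ether | Oc1cc(OCC)c(Cc2c(OCc3ccccc3)cc(OCc3ccccc3)c(C(=O)CCC)c2OCc2ccccc2)c(O[Si](C(C)C)(C(C)C)C(C)C)c1Cc1c(OCc2ccccc2)c(C)c(OCc2ccccc2)c(C(=O)CCC)c1OCc1ccccc1
A2 | alternative 1 | triisopropylsiloxyalkyne carrying tribenzylated ring D (fragment 1) | CC(C)[Si](OC#CCc1c(OCc2ccccc2)c(C)c(OCc2ccccc2)c(C(=O)CCC)c1OCc1ccccc1)(C(C)C)C(C)C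
A3 | alternative 1 | 3-ethoxy-2-(arylmethyl)cyclobut-2-en-1-one carrying tribenzylated ring B (fragment 2) | CCOC1=C(Cc2c(OCc3ccccc3)cc(OCc3ccccc3)c(C(=O)CCC)c2OCc2ccccc2)C(=O)C1
A4 | alternative 2 | protected C–D dimer with one free phenol on ring D and one free carbon on ring C | CCCC(=O)c1c(OCc2ccccc2)c(C)c(O)c(Cc2c(OCc3ccccc3)cc(OCc3ccccc3)c(C(=O)CCC)c2OCc2ccccc2)c1OCc1ccccc1
A5 | alternative 2 | 3,5-bis(benzyloxy)-4-butanoyl-6-methyl-2-(trimethylsilyl)phenyl trifluoromethanesulfonate | CCCC(=O)c1c(OCc2ccccc2)c(C)c(OS(=O)(=O)C(F)(F)F)c([Si](C)(C)C)c1OCc1ccccc1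
A6 | alternative 2 | 2,4,6-tris(benzyloxy)-3-butanoylbenzaldehyde | CCCC(=O)c1c(OCc2ccccc2)cc(OCc2ccccc2)c(C=O)c1OCc1ccccc1
A7 | alternative 3 | B–C–D trimer with ring B as a diphenol monoethyl ether and rings C and D benzylated | CCCC(=O)c1c(O)cc(O)c(Cc2c(OCc3ccccc3)c(Cc3c(OCc4ccccc4)c(C)c(OCc4ccccc4)c(C(=O)CCC)c3OCc3ccccc3)c(OCc3ccccc3)c(C(=O)CCC)c2OCc2ccccc2)c1OCC
A8 | alternative 3 | 1-methoxy-1,3-bis(trimethylsilyloxy)buta-1,3-diene whose C4 carries the benzylated C–D arylmethyl arm (fragment 1) | COC(O[Si](C)(C)C)=CC(O[Si](C)(C)C)=CCc1c(OCc2ccccc2)c(Cc2c(OCc3ccccc3)c(C)c(OCc3ccccc3)c(C(=O)CCC)c2OCc2ccccc2)c(OCc2ccccc2)c(C(=O)CCC)c1OCc1ccccc1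
A9 | alternative 3 | 1-ethoxyhex-1-yn-3-one (fragment 2) | CCCC(=O)C#COCC
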